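(The readings stem from a simulated flask for substances that don't exist, noise included.)

This slurry is slow: after 120 min the ochre run holds 9.80% of the solid substrate as bis adduct plus tris adduct, so a pencil can go first.

common to all: solid substrate 17 mM

|  | partner | remark | time |
|---|---|---|---|
| ochre | 0.74 equiv | run made earlier |  |
| teal | 2.9 equiv | run made earlier |  |
| noon | 2.00 equiv |  | 2.5 h |
| midnight | 0.500 equiv |  | 2.5 h |

- ochre (time / min: bis adduct / %, tris adduct / %): 15.0: 0.3, 0.7; 30.0: 0, 0.9; 50.0: 1.6, 0; 60.0: 2.4, 1.4; 80.0: 3.1, 1.4; 90.0: 4.4, 0; 120: 8.0, 1.8
- teal (time / min: bis adduct / %, tris adduct / %): 6.00: 1.3, 0; 15.0: 3.8, 0; 30.0: 4.4, 2.9; 50.0: 12.0, 4.8; 60.0: 14.0, 7.3; 80.0: 22.1, 9.5; 120: 37.5, 12.9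

(readings scatter by 1 percentage point)

- which of these holds the largest part of the solid substrate at the end of noon (bis adduct / tris adduct / solid substrate / single product)
- which of these holds the largest part of the solid substrate at the end of midnight (bis adduct / tris adduct / solid substrate / single product)
- bis adduct at the end of midnight, in percent of the solid substrate charged

Bis adduct lies two partner steps from starting material. Our bench rule therefore takes the partner dose, equivalents charged times minutes, as the clock of a pseudo-first-order chain, and lets the adduct sum grow as its square. The runs test the clock: teal at 30.0 min has dose 87.0 equiv·min and ochre at 120 min has 88.8 equiv·min, and their sums read 7.30% and 9.80%, with each reading good to 1 percentage point. Pooled, dose 87.9 equiv·min gives 8.55%. That sets the dose scale 301 equiv·min, the dose at which the square would reach the whole charge.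

The border shows in teal. At 50.0 min the ratio of dose to scale is 0.482, and the square promises 23.3%, but the sum reads less, 16.8%. So the rule is fitted at 0.292 and has failed by 0.482.

Midnight stands inside, at ratio 0.249, so we reckon a sum of 6.22%. Teal's last tris-to-bis ratio, scaled by partner charged, makes that 5.88% bis adduct. With 0.500 equiv of partner charged, and each product taking at least one partner, we expect solid substrate to lead. Noon stands outside, at ratio 0.998, where single product is unread, so we leave its leader open.

The forecast names solid substrate for noon and solid substrate for midnight, with 5.5% bis adduct, less than ours, and holds that “This fits a dissolved starting material held at its solubility limit”.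

The flask gives bis adduct at noon, 35.6% against 27.8% of solid substrate. At midnight it gives solid substrate, 73.0%, with 5.51% bis adduct.

    starting material + partner → single product (k = 5.33 /M/min)
    partner + single product → bis adduct (k = 0.745 /M/min)
    partner + bis adduct ⇌ tris adduct (K = 14.0 /M, k = 2.56 /M/min)
    solid substrate ⇌ starting material, rate k4*(cs4 - [starting material]) while solid is left; crystals form when [starting material] > cs4 (solubility = 0.890 mM, k = 0.309 /min)

Midnight's adduct sum comes to 5.79% against our 6.22%. The neighbouring flask repeats midnight with 0.120 equiv of partner, which puts its ratio of dose to scale at 0.0599, well inside the border. The square then gives a sum of 0.359%. That flask holds 0.00578% tris adduct and 0.433% bis adduct.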